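The trans-3,4-dibenzyl-γ-butyrolactone core is taken apart at the two bonds that join the ring to its arms: lactone C4 (next to C5H2) to the dihydrobenzofuran arm and lactone C3 (next to C2=O) to the benzylic CH2 of the open-chain arm. Because C3 and C4 are the α and β carbons of a 2(5H)-furanone, one tandem conjugate addition–enolate alkylation on (5S)-5-menthyloxy-2(5H)-furanone joins all three fragments and sets both lactone stereocentres. The precursors are a lithiated 2-aryl-1,3-dithiane carrying the finished trans-dihydrobenzofuran and a benzylic bromide carrying the silylated 1,3-diol, both derived from one anti-aldol diol.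

Key step: step 20

Remark: the aldol of step 7 is assumed to follow the sense of a magnesium-chelated Z-enolate attacked anti to the benzyl group of the (S)-auxiliary, giving the (2R,3S) adduct; if the arylacetyl imide reacted with the opposite facial sense, the (R)-auxiliary would be used and nothing else would change.

Abbreviations: TBS = tert-butyldimethylsilyl; Bn = benzyl; Men = (1S,2R,5S)-menthyl; group A (open arm) = 3-[(1S,2S)-1-(4-benzyloxy-3-methoxyphenyl)-1,3-bis(TBS-oxy)propan-2-yl]-4-(TBS-oxy)-5-methoxyphenyl; group B (closed arm) = (2R,3S)-2-(4-benzyloxy-3-methoxyphenyl)-3-(TBS-oxymethyl)-7-methoxy-2,3-dihydrobenzofuran-5-yl.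

**Arylacetic acid and common diol (steps 1–8)**

Step 1
Reactants: 1 methyl vanillate (methyl 4-hydroxy-3-methoxybenzoate)
Product: 2 methyl 4-(allyloxy)-3-methoxybenzoate
Conditions: allyl bromide, K2CO3, acetone, reflux
Reagents that add atoms: allyl bromide (C=CCBr)
Why: Williamson ether synthesis in which the phenoxide formed with K2CO3 displaces bromide from the allylic halide, with no stereocentre involved.

Step 2
Reactants: 2 methyl 4-(allyloxy)-3-methoxybenzoate
Product: 3 methyl 3-allyl-4-hydroxy-5-methoxybenzoate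
Conditions: N,N-diethylaniline, 200 °C
Reagents that add atoms: none
Why: Aromatic Claisen rearrangement, in which the [3,3]-sigmatropic shift can only deliver the allyl group to the single free ortho position and tautomerisation restores the phenol.

Step 3
Reactants: 3 methyl 3-allyl-4-hydroxy-5-methoxybenzoate
Product: 4 methyl 3-allyl-4-(TBS-oxy)-5-methoxybenzoate
Conditions: TBSCl, imidazole, DMF, rt to 40 °C
Reagents that add atoms: tert-butyldimethylsilyl chloride (CC(C)(C)[Si](C)(C)Cl)
Why: Imidazole-promoted silylation of the phenol gives an aryl silyl ether that should survive the oxidations, the acylation and the aldol step yet can later be removed selectively with mild base.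

Step 4
Reactants: 4 methyl 3-allyl-4-(TBS-oxy)-5-methoxybenzoate
Product: 5 methyl 4-(TBS-oxy)-3-methoxy-5-(2-oxoethyl)benzoate
Conditions: OsO4 (cat.), NaIO4, 2,6-lutidine, dioxane/H2O, rt
Reagents that add atoms: sodium periodate ([Na+].[O-]I(=O)(=O)=O), the terminal oxidant that supplies the aldehyde oxygen through osmium tetroxide (O=[Os](=O)(=O)=O)
Why: Lemieux–Johnson cleavage (OsO4-catalysed dihydroxylation of the terminal alkene, then NaIO4 glycol cleavage, with 2,6-lutidine to suppress over-oxidation) shortens the allyl group to the arylacetaldehyde without touching the arene.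

Step 5
Reactants: 5 methyl 4-(TBS-oxy)-3-methoxy-5-(2-oxoethyl)benzoate
Product: 6 2-[2-(TBS-oxy)-3-methoxy-5-(methoxycarbonyl)phenyl]acetic acid
Conditions: NaClO2, NaH2PO4, 2-methyl-2-butene, t-BuOH/H2O, 0 °C to rt
Reagents that add atoms: sodium chlorite ([Na+].[O-]Cl=O)
Why: Pinnick oxidation converts the enolisable arylacetaldehyde into the acid under buffered conditions, with 2-methyl-2-butene scavenging the HOCl that would otherwise chlorinate the electron-rich ring.

Step 6
Reactants: 6 2-[2-(TBS-oxy)-3-methoxy-5-(methoxycarbonyl)phenyl]acetic acid; 7 (S)-4-benzyl-2-oxazolidinone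
Product: 9 (S)-4-benzyl-3-{[2-(TBS-oxy)-3-methoxy-5-(methoxycarbonyl)phenyl]acetyl}-2-oxazolidinone, via mixed pivalic anhydride 8 (not isolated)
Conditions: PivCl, Et3N, THF, −20 °C; then LiCl, 7, −20 °C to rt
Reagents that add atoms: none
Why: N-acylation of the oxazolidinone through the mixed pivalic anhydride with LiCl/Et3N activation takes place at the less hindered arylacetyl carbonyl, and the only stereocentre is the one bought with the auxiliary.

Step 7
Reactants: 9 arylacetyl imide; 10 4-benzyloxy-3-methoxybenzaldehyde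
Product: 12 (4S)-4-benzyl-3-{(2R,3S)-3-(4-benzyloxy-3-methoxyphenyl)-3-hydroxy-2-[2-(TBS-oxy)-3-methoxy-5-(methoxycarbonyl)phenyl]propanoyl}-2-oxazolidinone, via O-trimethylsilyl aldol ether 11 (not isolated)
Conditions: MgCl2 (20 mol%), Et3N, TMSCl, EtOAc, rt; then 1 M HCl/THF, 0 °C
Reagents that add atoms: none
Why: Evans MgCl2-catalysed direct anti-aldol reaction (soft enolisation by MgCl2/Et3N, silylation of the aldolate by TMSCl to release the metal), best with non-enolisable aromatic aldehydes such as 10, in which the magnesium-chelated Z-enolate is attacked anti to the auxiliary benzyl group through a boat-like transition state, which should set C2 as R and C3 as S with the anti relationship.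

Step 8
Reactants: 12 anti-aldol adduct
Product: 13 methyl 3-[(1S,2S)-1-(4-benzyloxy-3-methoxyphenyl)-1,3-dihydroxypropan-2-yl]-4-(TBS-oxy)-5-methoxybenzoate
Conditions: NaBH4, THF/H2O, 0 °C to rt
Reagents that add atoms: none
Why: Reductive removal of the auxiliary with NaBH4 in wet THF reduces the activated imide carbonyl to the primary alcohol, returns the oxazolidinone and leaves the less electrophilic aryl methyl ester and both stereocentres untouched.

**Closed arm, fragment 1 (steps 9–14)**

Step 9
Reactants: 13 common (1S,2S)-diol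
Product: 14 methyl 3-[(1S,2S)-1-(4-benzyloxy-3-methoxyphenyl)-1-hydroxy-3-(TBS-oxy)propan-2-yl]-4-(TBS-oxy)-5-methoxybenzoate
Conditions: TBSCl (1.05 equiv), imidazole, CH2Cl2, 0 °C
Reagents that add atoms: tert-butyldimethylsilyl chloride (CC(C)(C)[Si](C)(C)Cl)
Why: Kinetic silylation selects the unhindered primary hydroxyl over the secondary benzylic one, which sits between an aryl group and a tertiary carbon.

Step 10
Reactants: 14 primary silyl ether
Product: 15 methyl 4-hydroxy-3-[(1S,2S)-1-(4-benzyloxy-3-methoxyphenyl)-1-hydroxy-3-(TBS-oxy)propan-2-yl]-5-methoxybenzoate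
Conditions: K2CO3 (0.3 equiv), MeOH, 0 °C to rt
Reagents that add atoms: none
Why: Base-catalysed methanolysis cleaves only the aryl silyl ether because the phenoxide para to the ester is a much better leaving group than an alkoxide, so the primary alkyl silyl ether and the methyl ester remain.

Step 11
Reactants: 15 phenol with free benzylic carbinol
Product: 16 methyl (2R,3S)-2-(4-benzyloxy-3-methoxyphenyl)-3-(TBS-oxymethyl)-7-methoxy-2,3-dihydrobenzofuran-5-carboxylate
Conditions: PPh3, DIAD, THF, 0 °C to rt
Reagents that add atoms: none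
Why: Intramolecular Mitsunobu etherification in which the acidic phenol displaces the oxyphosphonium group of the activated benzylic carbinol in a 5-exo-tet SN2 closure with inversion, turning the (1S) carbinol into C2 (R) of the 2,3-trans-dihydrobenzofuran, the same ring that any competing ionised pathway would also favour.

Step 12
Reactants: 16 dihydrobenzofuran methyl ester
Product: 17 [(2R,3S)-2-(4-benzyloxy-3-methoxyphenyl)-3-(TBS-oxymethyl)-7-methoxy-2,3-dihydrobenzofuran-5-yl]methanol (B–CH2OH)
Conditions: i-Bu2AlH, CH2Cl2, −78 to 0 °C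
Reagents that add atoms: none
Why: i-Bu2AlH reduces the aryl ester to the benzylic alcohol and does not affect the silyl ether, the benzyl ether or the cyclic benzylic ether.

Step 13
Reactants: 17 benzylic alcohol B–CH2OH
Product: 18 (2R,3S)-2-(4-benzyloxy-3-methoxyphenyl)-3-(TBS-oxymethyl)-7-methoxy-2,3-dihydrobenzofuran-5-carbaldehyde (B–CHO)
Conditions: MnO2, CH2Cl2, rt
Reagents that add atoms: none
Why: MnO2 oxidation is selective for benzylic alcohols, stops at the aldehyde and runs under neutral conditions.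

Step 14
Reactants: 18 aldehyde B–CHO
Product: 19 2-(group B)-1,3-dithiane (fragment 1)
Conditions: HS(CH2)3SH, MgBr2·OEt2 (0.2 equiv), Et2O/CH2Cl2, rt
Reagents that add atoms: propane-1,3-dithiol (SCCCS)
Why: Lewis-acid-catalysed dithioacetalisation of the aromatic aldehyde with MgBr2·OEt2, mild enough to spare the silyl ether and the acid-sensitive 2-aryl-dihydrobenzofuran ether, installs the acyl-anion equivalent needed for the coupling.

**Open arm, fragment 2 (steps 15–17)**

Step 15
Reactants: 13 common (1S,2S)-diol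
Product: 20 methyl 3-[(1S,2S)-1-(4-benzyloxy-3-methoxyphenyl)-1,3-bis(TBS-oxy)propan-2-yl]-4-(TBS-oxy)-5-methoxybenzoate (A–CO2Me)
Conditions: TBSOTf, 2,6-lutidine, CH2Cl2, −78 to 0 °C
Reagents that add atoms: tert-butyldimethylsilyl triflate (CC(C)(C)[Si](C)(C)OS(=O)(=O)C(F)(F)F)
Why: Silylation with the silyl triflate and a hindered pyridine base caps both the primary and the hindered secondary benzylic hydroxyl under non-ionising conditions, so the carbinol configuration is kept.

Step 16
Reactants: 20 tris-silyl ester A–CO2Me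
Product: 21 benzylic alcohol A–CH2OH
Conditions: i-Bu2AlH, CH2Cl2, −78 °C
Reagents that add atoms: none
Why: i-Bu2AlH reduction of the aryl ester gives the benzylic alcohol, and the three silyl ethers and the benzyl ether are inert to the hydride.

Step 17
Reactants: 21 benzylic alcohol A–CH2OH
Product: 22 benzylic bromide A–CH2Br (fragment 2)
Conditions: CBr4, PPh3, CH2Cl2, 0 °C; used crude at once
Reagents that add atoms: carbon tetrabromide (BrC(Br)(Br)Br)
Why: Appel bromination converts the unhindered primary benzylic alcohol into the bromide under neutral conditions, and the labile para-silyloxybenzyl bromide is used at once without chromatography.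

**Furanone, fragment 3 (steps 18–19)**

Step 18
Reactants: 23 furfural
Product: 25 5-hydroxy-2(5H)-furanone (racemic), via furfural endoperoxide 24 (not isolated)
Conditions: O2, visible light, methylene blue (cat.), MeOH, rt
Reagents that add atoms: dioxygen (O=O)
Why: Dye-sensitised singlet-oxygen [4+2] cycloaddition to the furan gives the endoperoxide, which methanol fragments with loss of the formyl carbon as methyl formate to leave the racemic hydroxybutenolide.

Step 19
Reactants: 25 5-hydroxy-2(5H)-furanone; 26 (1S,2R,5S)-(+)-menthol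
Product: 27 (5S)-5-[(1S,2R,5S)-menthyloxy]-2(5H)-furanone (fragment 3)
Conditions: camphorsulfonic acid (cat.), toluene, reflux (Dean–Stark); crystallisation from petroleum ether
Reagents that add atoms: none
Why: Acid-catalysed acetalisation through the cyclic oxocarbenium ion gives both C5 epimers, which equilibrate under the acid while the (5S) epimer, the mirror image of the well-known crystalline (5R)-l-menthyloxy compound, is removed by crystallisation, so C5 is set by crystallisation-driven selection.

**Coupling and end game (steps 20–24)**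

Step 20
Reactants: 19 dithiane of the closed arm (fragment 1); 27 (5S)-menthyloxyfuranone (fragment 3); 22 benzylic bromide of the open arm (fragment 2)
Product: 30 (3S,4S,5S)-3-(A–CH2)-4-[2-(group B)-1,3-dithian-2-yl]-5-[(1S,2R,5S)-menthyloxy]dihydrofuran-2(3H)-one (3,4-trans-4,5-trans), via lithiated dithiane 28 (not isolated), via lithium lactone enolate 29 (not isolated)
Conditions: n-BuLi, THF, −78 to −30 °C; 27, −78 °C; then 22, DMPU, −78 to −20 °C
Reagents that add atoms: none
Why: n-BuLi removes the dithiane C2–H of 19 (the only C–H acidic enough at low temperature), the soft sulfur-stabilised carbanion 28 adds in Michael fashion to C4 of butenolide 27, and the lithium enolate 29 so formed, activated by DMPU, is benzylated at C3 by bromide 22 in an SN2 reaction. The closest known reaction type is the tandem conjugate addition–enolate alkylation of lithiated 2-aryl-1,3-dithianes with 5-menthyloxy-2(5H)-furanones and benzylic halides, established for trans-dibenzylbutyrolactone lignans. No ring is closed: the lactone ring is delivered intact by 27 and the step only forms the C4–C(dithiane) and C3–CH2 bonds. The new C4 stereocentre is controlled by the C5 menthyloxy acetal centre of 27 (attack on the opposite face), and the new C3 stereocentre by the bulky C4 substituent just installed (alkylation on the opposite face), which should give the 3,4-trans-4,5-trans adduct. The step needs 1,4- rather than 1,2-addition, secured by the soft dithiane anion, and clean facial control with C-monoalkylation, secured by the C5 substituent and the crowded C4 centre; both reacting benzylic carbons lie between two unsubstituted ortho positions, every hydroxyl is silylated or benzylated, and the carbonyl and CH2O ends of the lactone are already differentiated in 27, so the open arm ends next to C2=O and the closed arm next to C5.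

Step 21
Reactants: 30 three-component adduct
Product: 31 (3S,4S,5S)-3-(A–CH2)-4-(B–CH2)-5-[(1S,2R,5S)-menthyloxy]dihydrofuran-2(3H)-one
Conditions: NiCl2·6H2O, NaBH4, MeOH/THF, 0 °C
Reagents that add atoms: none
Why: Reductive desulfurisation with nickel boride (Ni2B) generated in situ cleaves the benzylic C–S bonds of the dithiane to CH2 without cleaving aryl benzyl ethers or alkyl silyl ethers and without touching any stereocentre.

Step 22
Reactants: 31 desulfurised lactone acetal
Product: 33 (3S,4S)-4-(B–CH2)-3-{3-[(1S,2S)-1-(4-benzyloxy-3-methoxyphenyl)-1,3-bis(TBS-oxy)propan-2-yl]-4-hydroxy-5-methoxybenzyl}dihydrofuran-2(3H)-one, via ring-opened hydroxy carboxylate 32 (not isolated)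
Conditions: KOH, NaBH4, EtOH/THF/H2O, 0 °C to rt; then 1 M HCl to pH 3, rt
Reagents that add atoms: none
Why: Saponification–reduction of the acyl acetal, in which hydroxide opens the pseudo-ester to the carboxylate and a hemiacetal that expels menthol, NaBH4 reduces the aldehyde as it forms, acidification closes the γ-lactone by 5-exo-trig acyl substitution and hydroxide also removes the aryl silyl group, while C3 and C4 stay trans, the arrangement also favoured thermodynamically.

Step 23
Reactants: 33 silyl-protected lactone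
Product: 34 dibenzyl ether of the target, (3S,4S)-lactone with free 1,3-diol, free CH2OH on the dihydrobenzofuran and free central phenol
Conditions: Bu4NF, AcOH (1:1), THF, 0 °C to rt
Reagents that add atoms: none
Why: Fluoride desilylation buffered with AcOH removes the three alkyl silyl ethers without opening or epimerising the lactone, and because the outer phenols are still benzylated no quinone methide can form from the benzylic carbinol or the dihydrobenzofuran.

Step 24
Reactants: 34 dibenzyl ether of the target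
Product: 35 target CNP0186558.3
Conditions: H2 (1 atm), 10% Pd/C, EtOAc/MeOH, rt, stopped after two equivalents of H2
Reagents that add atoms: none
Why: Catalytic hydrogenolysis of aryl benzyl ethers over Pd/C under neutral conditions is much faster than hydrogenolysis of the secondary benzylic alcohol or of the cyclic benzylic ether, so stopping after uptake of two equivalents of H2 should give the target without any acid.

**Compound list**

1 | methyl vanillate | COC(=O)c1ccc(O)c(OC)c1 | starting material
2 | methyl 4-(allyloxy)-3-methoxybenzoate | COC(=O)c1ccc(OCC=C)c(OC)c1 | intermediate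
3 | methyl 3-allyl-4-hydroxy-5-methoxybenzoate | COC(=O)c1cc(CC=C)c(O)c(OC)c1 | intermediate
4 | methyl 3-allyl-4-(TBS-oxy)-5-methoxybenzoate | COC(=O)c1cc(CC=C)c(O[Si](C)(C)C(C)(C)C)c(OC)c1 | intermediate
5 | methyl 4-(TBS-oxy)-3-methoxy-5-(2-oxoethyl)benzoate | COC(=O)c1cc(CC=O)c(O[Si](C)(C)C(C)(C)C)c(OC)c1 | intermediate
6 | 2-[2-(TBS-oxy)-3-methoxy-5-(methoxycarbonyl)phenyl]acetic acid | COC(=O)c1cc(CC(=O)O)c(O[Si](C)(C)C(C)(C)C)c(OC)c1 | intermediate
7 | (S)-4-benzyl-2-oxazolidinone | O=C1N[C@@H](Cc2ccccc2)CO1 | starting material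
8 | mixed pivalic anhydride of acid 6 | COC(=O)c1cc(CC(=O)OC(=O)C(C)(C)C)c(O[Si](C)(C)C(C)(C)C)c(OC)c1 | intermediate
9 | arylacetyl imide of (S)-4-benzyl-2-oxazolidinone | COC(=O)c1cc(CC(=O)N2[C@@H](Cc3ccccc3)COC2=O)c(O[Si](C)(C)C(C)(C)C)c(OC)c1 | intermediate
10 | 4-benzyloxy-3-methoxybenzaldehyde | COc1cc(C=O)ccc1OCc1ccccc1 | starting material
11 | O-trimethylsilyl ether of the (2R,3S) anti-aldol adduct | O=C(N1[C@@H](Cc2ccccc2)COC1=O)[C@H](c1cc(C(=O)OC)cc(OC)c1O[Si](C)(C)C(C)(C)C)[C@H](O[Si](C)(C)C)c1ccc(OCc2ccccc2)c(OC)c1 | intermediate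
12 | (2R,3S) anti-aldol adduct on the (S)-auxiliary | O=C(N1[C@@H](Cc2ccccc2)COC1=O)[C@H](c1cc(C(=O)OC)cc(OC)c1O[Si](C)(C)C(C)(C)C)[C@H](O)c1ccc(OCc2ccccc2)c(OC)c1 | intermediate
13 | common (1S,2S)-1,2-diarylpropane-1,3-diol | OC[C@H](c1cc(C(=O)OC)cc(OC)c1O[Si](C)(C)C(C)(C)C)[C@H](O)c1ccc(OCc2ccccc2)c(OC)c1 | intermediate
14 | primary TBS ether of diol 13 | CC(C)(C)[Si](C)(C)OC[C@H](c1cc(C(=O)OC)cc(OC)c1O[Si](C)(C)C(C)(C)C)[C@H](O)c1ccc(OCc2ccccc2)c(OC)c1 | intermediate
15 | phenol with free (1S) benzylic carbinol and primary TBS ether | CC(C)(C)[Si](C)(C)OC[C@H](c1cc(C(=O)OC)cc(OC)c1O)[C@H](O)c1ccc(OCc2ccccc2)c(OC)c1 | intermediate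
16 | trans-(2R,3S)-dihydrobenzofuran methyl ester | COC(=O)c1cc(OC)c2c(c1)[C@@H](CO[Si](C)(C)C(C)(C)C)[C@H](c1ccc(OCc3ccccc3)c(OC)c1)O2 | intermediate
17 | dihydrobenzofuran benzylic alcohol B–CH2OH | OCc1cc(OC)c2c(c1)[C@@H](CO[Si](C)(C)C(C)(C)C)[C@H](c1ccc(OCc3ccccc3)c(OC)c1)O2 | intermediate
18 | dihydrobenzofuran aldehyde B–CHO | O=Cc1cc(OC)c2c(c1)[C@@H](CO[Si](C)(C)C(C)(C)C)[C@H](c1ccc(OCc3ccccc3)c(OC)c1)O2 | intermediate
19 | 2-(group B)-1,3-dithiane (fragment 1) | C1CSC(SC1)c1cc(OC)c2c(c1)[C@@H](CO[Si](C)(C)C(C)(C)C)[C@H](c1ccc(OCc3ccccc3)c(OC)c1)O2 | intermediate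
20 | tris-silyl methyl ester A–CO2Me | COC(=O)c1cc(OC)c(O[Si](C)(C)C(C)(C)C)c(c1)[C@@H](CO[Si](C)(C)C(C)(C)C)[C@H](O[Si](C)(C)C(C)(C)C)c1ccc(OCc2ccccc2)c(OC)c1 | intermediate
21 | benzylic alcohol A–CH2OH | OCc1cc(OC)c(O[Si](C)(C)C(C)(C)C)c(c1)[C@@H](CO[Si](C)(C)C(C)(C)C)[C@H](O[Si](C)(C)C(C)(C)C)c1ccc(OCc2ccccc2)c(OC)c1 | intermediate
22 | benzylic bromide A–CH2Br (fragment 2) | BrCc1cc(OC)c(O[Si](C)(C)C(C)(C)C)c(c1)[C@@H](CO[Si](C)(C)C(C)(C)C)[C@H](O[Si](C)(C)C(C)(C)C)c1ccc(OCc2ccccc2)c(OC)c1 | intermediate
23 | furfural | O=Cc1ccco1 | starting material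
24 | furfural endoperoxide (2,3,7-trioxabicyclo[2.2.1]hept-5-ene-1-carbaldehyde) | O=CC12C=CC(OO1)O2 | intermediate
25 | 5-hydroxy-2(5H)-furanone | O=C1C=CC(O)O1 | intermediate
26 | (1S,2R,5S)-(+)-menthol | C[C@H]1CC[C@@H]([C@H](C1)O)C(C)C | starting material
27 | (5S)-5-[(1S,2R,5S)-menthyloxy]-2(5H)-furanone (fragment 3) | O=C1C=C[C@@H](O[C@H]2C[C@@H](C)CC[C@@H]2C(C)C)O1 | intermediate
28 | 2-lithio derivative of dithiane 19 | [Li]C1(SCCCS1)c1cc(OC)c2c(c1)[C@@H](CO[Si](C)(C)C(C)(C)C)[C@H](c1ccc(OCc3ccccc3)c(OC)c1)O2 | intermediate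
29 | lithium enolate of the conjugate adduct | C1=C(O[Li])O[C@H](O[C@H]2C[C@@H](C)CC[C@@H]2C(C)C)[C@H]1C1(SCCCS1)c1cc(OC)c2c(c1)[C@@H](CO[Si](C)(C)C(C)(C)C)[C@H](c1ccc(OCc3ccccc3)c(OC)c1)O2 | intermediate
30 | three-component adduct, 3,4-trans-4,5-trans lactone acetal | C(c1cc(OC)c(O[Si](C)(C)C(C)(C)C)c(c1)[C@@H](CO[Si](C)(C)C(C)(C)C)[C@H](O[Si](C)(C)C(C)(C)C)c1ccc(OCc2ccccc2)c(OC)c1)[C@@H]3C(=O)O[C@H](O[C@H]6C[C@@H](C)CC[C@@H]6C(C)C)[C@H]3C4(SCCCS4)c4cc(OC)c5c(c4)[C@@H](CO[Si](C)(C)C(C)(C)C)[C@H](c4ccc(OCc6ccccc6)c(OC)c4)O5 | intermediate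
31 | desulfurised lactone acetal | C(c1cc(OC)c(O[Si](C)(C)C(C)(C)C)c(c1)[C@@H](CO[Si](C)(C)C(C)(C)C)[C@H](O[Si](C)(C)C(C)(C)C)c1ccc(OCc2ccccc2)c(OC)c1)[C@@H]3C(=O)O[C@H](O[C@H]6C[C@@H](C)CC[C@@H]6C(C)C)[C@H]3Cc4cc(OC)c5c(c4)[C@@H](CO[Si](C)(C)C(C)(C)C)[C@H](c4ccc(OCc6ccccc6)c(OC)c4)O5 | intermediate
32 | dipotassium salt of the ring-opened (2S,3S) 4-hydroxy acid with phenoxide | C(c1cc(OC)c([O-])c(c1)[C@@H](CO[Si](C)(C)C(C)(C)C)[C@H](O[Si](C)(C)C(C)(C)C)c1ccc(OCc2ccccc2)c(OC)c1)[C@H](C(=O)[O-])[C@@H](CO)Cc4cc(OC)c5c(c4)[C@@H](CO[Si](C)(C)C(C)(C)C)[C@H](c4ccc(OCc6ccccc6)c(OC)c4)O5.[K+].[K+] | intermediate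
33 | protected (3S,4S)-dibenzylbutyrolactone with free central phenol | C(c1cc(OC)c(O)c(c1)[C@@H](CO[Si](C)(C)C(C)(C)C)[C@H](O[Si](C)(C)C(C)(C)C)c1ccc(OCc2ccccc2)c(OC)c1)[C@@H]3C(=O)OC[C@H]3Cc4cc(OC)c5c(c4)[C@@H](CO[Si](C)(C)C(C)(C)C)[C@H](c4ccc(OCc6ccccc6)c(OC)c4)O5 | intermediate
34 | dibenzyl ether of the target | C(c1cc(OC)c(O)c(c1)[C@@H](CO)[C@H](O)c1ccc(OCc2ccccc2)c(OC)c1)[C@@H]3C(=O)OC[C@H]3Cc4cc(OC)c5c(c4)[C@@H](CO)[C@H](c4ccc(OCc6ccccc6)c(OC)c4)O5 | intermediate
35 | CNP0186558.3 | COc1cc([C@@H](O)[C@H](CO)c2cc(C[C@@H]3C(=O)OC[C@H]3Cc3cc(OC)c4c(c3)[C@@H](CO)[C@H](c3ccc(O)c(OC)c3)O4)cc(OC)c2O)ccc1O | target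

**Step count**

Total: 24 steps. Longest linear sequence: 19 steps (steps 1–14, then 20–24).

**Three steps most likely to fail**

Step 7 (anti-aldol). The hindered ortho-silyloxy arylacetyl enolate may react with poor diastereoselectivity or with the opposite facial sense, and the adduct may erode by retro-aldol reaction. The fallback sets out from acid 6 and comes back at phenol 15. Acid 6 would be coupled (PivCl, Et3N, LiCl, as in step 6) with (R)-4-benzyl-2-oxazolidinone to give the enantiomeric-auxiliary arylacetyl imide F1. Its dibutylboron Z-enolate (Bu2BOTf, i-Pr2NEt, CH2Cl2, −78 °C) would undergo the Evans syn-aldol reaction with 10, well established for arylacetyl imides and aromatic aldehydes, to give the (2R,3R) syn adduct F2. NaBH4 in THF/H2O would give the (1R,2S) syn diol F3, and TBSCl/imidazole its primary silyl ether F4. Mitsunobu esterification (4-nitrobenzoic acid, PPh3, DIAD) would invert the carbinol to the (1S) 4-nitrobenzoate F5. K2CO3 in MeOH would then remove the ester and the aryl silyl group together and deliver 15. The closed arm would continue from 15 by steps 11 to 14, and the open arm would be taken from 15 by silylating both free hydroxyls with TBSOTf/2,6-lutidine, which gives 20.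

Step 20 (three-component coupling). C-alkylation of the crowded enolate may be slow, so that proton transfer or decomposition of the benzylic bromide wins and the conjugate adduct is left unalkylated. The fallback sets out from 19 and 27 and comes back at 31. The conjugate addition of 28 to 27 would be run alone and quenched with NH4Cl to give the 4-substituted lactone acetal F6. Nickel boride (Ni2B, from NiCl2·6H2O and NaBH4) would convert it into the 4-benzyl lactone acetal F7. Its much less crowded lithium enolate (LiN(SiMe3)2, THF, −78 °C, DMPU) would then be alkylated with 22 anti to the C4 benzyl group, the classical trans-selective benzylation of β-benzyl-γ-butyrolactones, to give 31 directly.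

Step 11 (Mitsunobu ring closure). Displacement at the crowded, electron-rich benzylic carbinol may be slow and elimination towards a stilbene may compete. The fallback sets out from diol 13 and comes back at 16. The aryl silyl ether would be removed first (K2CO3, MeOH) to give the phenol diol F8. Catalytic p-TsOH in CH2Cl2 at 0 °C would ionise only the para-benzyloxybenzylic carbinol, and the phenol would trap the cation to give the trans-dihydrobenzofuran alcohol F9. The 2,3-trans ring is preferred kinetically and thermodynamically, and the primary alcohol could only close a strained oxetane. TBSCl/imidazole would then give 16.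

Further compounds
F1 | step 7 | arylacetyl imide of (R)-4-benzyl-2-oxazolidinone | COC(=O)c1cc(CC(=O)N2[C@H](Cc3ccccc3)COC2=O)c(O[Si](C)(C)C(C)(C)C)c(OC)c1
F2 | step 7 | (2R,3R) syn-aldol adduct on the (R)-auxiliary | O=C(N1[C@H](Cc2ccccc2)COC1=O)[C@H](c1cc(C(=O)OC)cc(OC)c1O[Si](C)(C)C(C)(C)C)[C@@H](O)c1ccc(OCc2ccccc2)c(OC)c1
F3 | step 7 | (1R,2S) syn diol | OC[C@H](c1cc(C(=O)OC)cc(OC)c1O[Si](C)(C)C(C)(C)C)[C@@H](O)c1ccc(OCc2ccccc2)c(OC)c1
F4 | step 7 | primary TBS ether of the syn diol | CC(C)(C)[Si](C)(C)OC[C@H](c1cc(C(=O)OC)cc(OC)c1O[Si](C)(C)C(C)(C)C)[C@@H](O)c1ccc(OCc2ccccc2)c(OC)c1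
F5 | step 7 | (1S) 4-nitrobenzoate after Mitsunobu inversion | CC(C)(C)[Si](C)(C)OC[C@H](c1cc(C(=O)OC)cc(OC)c1O[Si](C)(C)C(C)(C)C)[C@H](OC(=O)c1ccc(cc1)[N+](=O)[O-])c1ccc(OCc2ccccc2)c(OC)c1
F6 | step 20 | 4-[2-(group B)-1,3-dithian-2-yl]-5-menthyloxy lactone acetal (4,5-trans) | C1C(=O)O[C@H](O[C@H]2C[C@@H](C)CC[C@@H]2C(C)C)[C@H]1C1(SCCCS1)c1cc(OC)c2c(c1)[C@@H](CO[Si](C)(C)C(C)(C)C)[C@H](c1ccc(OCc3ccccc3)c(OC)c1)O2
F7 | step 20 | 4-(B–CH2)-5-menthyloxy lactone acetal (4,5-trans) | C1C(=O)O[C@H](O[C@H]2C[C@@H](C)CC[C@@H]2C(C)C)[C@H]1Cc1cc(OC)c2c(c1)[C@@H](CO[Si](C)(C)C(C)(C)C)[C@H](c1ccc(OCc3ccccc3)c(OC)c1)O2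
F8 | step 11 | phenol (1S,2S)-diol | OC[C@H](c1cc(C(=O)OC)cc(OC)c1O)[C@H](O)c1ccc(OCc2ccccc2)c(OC)c1
F9 | step 11 | trans-(2R,3S)-dihydrobenzofuran ester with free CH2OH | COC(=O)c1cc(OC)c2c(c1)[C@@H](CO)[C@H](c1ccc(OCc3ccccc3)c(OC)c1)O2
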